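**Plan**
- Retrosynthesis: the C2–C3 bond of ring C is cut first (a 1,3 oxygen-to-carbon shift run backwards), giving a 2-aryl-4-methylidene-4H-1,3-benzodioxine. Then the two acetal C–O bonds are cut (salicylic acid + 2,4-bis(methoxymethoxy)benzaldehyde), then C6–prenyl (para-Claisen–Cope), C8–CH2 (Negishi) and the lavandulyl Cα–CH2 bond (Evans alkylation).
- Forward: lavandulyl iodide (steps 1–4); ring A by MOM protection, ortho-iodination, Negishi coupling, O-prenylation, Claisen–Cope shift and saponification (steps 5–10); benzodioxinone formation and methylenation (steps 12–13); rearrangement closes ring C (step 14); MOM removal (step 15).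
- Enabling feature: C2 sits between ring oxygen O1 and ring B, which carries oxygens ortho and para to it, so an acetal at C2 ionises to a strongly stabilised oxocarbenium ion. C3–C4 can be carried as an enol ether, so a Petasis–Ferrier-type rearrangement turns the easily made benzodioxine skeleton into the chroman-4-one.
- Stereochemistry: the lavandulyl centre comes from (S)-4-benzyl-oxazolidinone (dienolate alkylation) and is carried unchanged. C2 (S) is set by a chiral phosphoric acid acting on the ion pair in step 14; the racemic acetal centre of the precursor is erased there.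

Key step: step 14

Assumption: the sense of induction of the chiral phosphoric acid in step 14 cannot be predicted with confidence. The route is written for the enantiomer of the acid that gives the (2S)-epimer, to be identified from the first run (the C2 epimers are diastereomers because of the lavandulyl centre).

Remark: "lavandulyl" means 5-methyl-2-(prop-1-en-2-yl)hex-4-en-1-yl. The same spatial arrangement is (S) in the alcohol, iodide and zinc reagent and (R) once the CH2 group carries the arene, because CH2–aryl ranks below isopropenyl.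

**Step 1**
Reactants: 1 (S)-4-benzyl-1,3-oxazolidin-2-one; 2 3-methylbut-2-enoyl chloride
Product: 4 (S)-4-benzyl-3-(3-methylbut-2-enoyl)-1,3-oxazolidin-2-one, via lithium oxazolidinide 3 (not isolated)
Conditions: n-BuLi, THF, −78 °C; then 2, −78 → 0 °C
Reagents that add atoms: none
Why: N-acylation of the lithiated oxazolidinone with the acid chloride, the standard entry to Evans imides.

**Step 2**
Reactants: 4 (S)-4-benzyl-3-(3-methylbut-2-enoyl)-1,3-oxazolidin-2-one; 5 1-bromo-3-methylbut-2-ene (prenyl bromide)
Product: 7 (4S)-4-benzyl-3-[(2S)-5-methyl-2-(prop-1-en-2-yl)hex-4-enoyl]-1,3-oxazolidin-2-one, via sodium dienolate 6 (not isolated)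
Conditions: NaN(SiMe3)2, THF, −78 °C; then 5, −78 → −40 °C; AcOH quench at −78 °C
Reagents that add atoms: none
Why: Evans asymmetric alkylation of the chelated Z(O)-dienolate at its α-carbon; prenyl bromide should approach the face opposite the benzyl group of the (S)-auxiliary, which sets the (2S) centre and leaves the alkene deconjugated as the isopropenyl group.

**Step 3**
Reactants: 7 (4S)-4-benzyl-3-[(2S)-5-methyl-2-(prop-1-en-2-yl)hex-4-enoyl]-1,3-oxazolidin-2-one
Product: 8 (S)-lavandulol [(2S)-5-methyl-2-(prop-1-en-2-yl)hex-4-en-1-ol]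
Conditions: LiBH4, H2O (1 equiv), Et2O, 0 °C
Reagents that add atoms: none
Why: Reductive cleavage of the N-acyl oxazolidinone by borohydride gives the primary alcohol without epimerising the α-centre and returns the auxiliary.

**Step 4**
Reactants: 8 (S)-lavandulol
Product: 9 (S)-lavandulyl iodide [(3S)-3-(iodomethyl)-2,6-dimethylhepta-1,5-diene]
Conditions: I2, PPh3, imidazole, CH2Cl2, 0 → 25 °C
Reagents that add atoms: iodine, II
Why: Appel-type iodination by SN2 displacement at the primary carbon; the adjacent stereocentre is not involved.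

**Step 5**
Reactants: 10 methyl 2,4,6-trihydroxybenzoate
Product: 11 methyl 2-hydroxy-4,6-bis(methoxymethoxy)benzoate
Conditions: MOMCl (2.1 equiv), i-Pr2NEt, CH2Cl2, 0 → 25 °C
Reagents that add atoms: chloromethyl methyl ether (MOMCl), COCCl
Why: Phenol alkylation protects the 4-OH and one ortho OH; the last ortho OH stays free because it is hydrogen-bonded to the ester carbonyl, and it marks the future ring oxygen O1.

**Step 6**
Reactants: 11 methyl 2-hydroxy-4,6-bis(methoxymethoxy)benzoate
Product: 12 methyl 2-hydroxy-3-iodo-4,6-bis(methoxymethoxy)benzoate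
Conditions: N-iodosuccinimide, CH2Cl2, 0 → 25 °C, dark
Reagents that add atoms: N-iodosuccinimide, O=C1CCC(=O)N1I
Why: Electrophilic aromatic iodination ortho to the free chelated phenol should be favoured over the more hindered position between the two MOM ethers, as in the analogous 2-hydroxy-4,6-dialkoxyaryl ketones.

**Step 7**
Reactants: 9 (S)-lavandulyl iodide; 12 methyl 2-hydroxy-3-iodo-4,6-bis(methoxymethoxy)benzoate
Product: 14 methyl 2-hydroxy-4,6-bis(methoxymethoxy)-3-[(2R)-lavandulyl]benzoate, via lavandulylzinc iodide 13 (not isolated)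
Conditions: Zn dust (activated with BrCH2CH2Br and Me3SiCl), LiCl, THF, 25 °C; then 12, Pd(OAc)2 (3 mol %), CPhos (6 mol %), THF, 25 °C, slow addition of the zinc reagent
Reagents that add atoms: none
Why: Negishi sp3–sp2 coupling: zinc insertion into the primary iodide, then coupling under zerovalent palladium with CPhos, which favours reductive elimination over β-hydride elimination and tolerates the chelated phenol; the stereocentre is β to zinc and is carried over unchanged.

**Step 8**
Reactants: 14 methyl 2-hydroxy-4,6-bis(methoxymethoxy)-3-[(2R)-lavandulyl]benzoate; 5 1-bromo-3-methylbut-2-ene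
Product: 15 methyl 4,6-bis(methoxymethoxy)-2-[(3-methylbut-2-en-1-yl)oxy]-3-[(2R)-lavandulyl]benzoate
Conditions: K2CO3, DMF, 40 °C
Reagents that add atoms: none
Why: Williamson O-alkylation of the phenolate with the allylic bromide; both ortho positions of this oxygen are now substituted.

**Step 9**
Reactants: 15 methyl 4,6-bis(methoxymethoxy)-2-[(3-methylbut-2-en-1-yl)oxy]-3-[(2R)-lavandulyl]benzoate
Product: 17 methyl 2-hydroxy-4,6-bis(methoxymethoxy)-5-(3-methylbut-2-en-1-yl)-3-[(2R)-lavandulyl]benzoate, via ortho-dienone 16 (not isolated)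
Conditions: Eu(fod)3 [tris(6,6,7,7,8,8,8-heptafluoro-2,2-dimethyloctane-3,5-dionato)europium] (10 mol %), toluene, 80 °C
Reagents that add atoms: none
Why: Europium-catalysed tandem Claisen–Cope (para-Claisen) rearrangement of an ortho-carbonyl aryl prenyl ether: with both ortho positions blocked, the 1,1-dimethylallyl dienone can only undergo the Cope shift to the free para position, which places a normal prenyl group at the future C6 and frees the phenol, and 80 °C is well below the onset of a Cope shift of the lavandulyl 1,5-diene.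

**Step 10**
Reactants: 17 methyl 2-hydroxy-4,6-bis(methoxymethoxy)-5-(3-methylbut-2-en-1-yl)-3-[(2R)-lavandulyl]benzoate
Product: 18 2-hydroxy-4,6-bis(methoxymethoxy)-5-(3-methylbut-2-en-1-yl)-3-[(2R)-lavandulyl]benzoic acid
Conditions: KOH, EtOH/H2O (4:1), 75 °C; then 1 M HCl to pH 4, 0 °C; used at once
Reagents that add atoms: potassium hydroxide, [K+].[OH-]
Why: Saponification of the salicylate ester, assisted by the ortho phenolate; MOM ethers and alkenes are inert to hydroxide, and cold acidification to pH 4 limits decarboxylation of the electron-rich acid.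

**Step 11**
Reactants: 19 2,4-dihydroxybenzaldehyde
Product: 20 2,4-bis(methoxymethoxy)benzaldehyde
Conditions: MOMCl (2.5 equiv), K2CO3, acetone, reflux
Reagents that add atoms: chloromethyl methyl ether (MOMCl), COCCl
Why: Exhaustive phenolate alkylation under conditions forcing enough for the chelated 2-OH.

**Step 12**
Reactants: 18 2-hydroxy-4,6-bis(methoxymethoxy)-5-(3-methylbut-2-en-1-yl)-3-[(2R)-lavandulyl]benzoic acid; 20 2,4-bis(methoxymethoxy)benzaldehyde
Product: 22 2-[2,4-bis(methoxymethoxy)phenyl]-5,7-bis(methoxymethoxy)-6-(3-methylbut-2-en-1-yl)-8-[(2R)-lavandulyl]-4H-1,3-benzodioxin-4-one (both C2 epimers), via bis(trimethylsilyl) derivative 21 (not isolated)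
Conditions: (Me3Si)2NH, CH2Cl2, 25 °C, evaporate; then 20, Me3SiOTf (10 mol %), 2,6-di-tert-butyl-4-methylpyridine (10 mol %), CH2Cl2, −78 → −40 °C; pyridine quench
Reagents that add atoms: none
Why: Silyl-mediated acetalisation as used for 1,3-dioxan-4-ones: Me3SiOTf activates the aldehyde toward the silyl ether/silyl ester pair and (Me3Si)2O is expelled; the acetal carbon forms as both epimers, which does not matter because it is ionised in step 14.

**Step 13**
Reactants: 22 2-[2,4-bis(methoxymethoxy)phenyl]-5,7-bis(methoxymethoxy)-6-(3-methylbut-2-en-1-yl)-8-[(2R)-lavandulyl]-4H-1,3-benzodioxin-4-one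
Product: 23 2-[2,4-bis(methoxymethoxy)phenyl]-5,7-bis(methoxymethoxy)-4-methylidene-6-(3-methylbut-2-en-1-yl)-8-[(2R)-lavandulyl]-4H-1,3-benzodioxine (both C2 epimers)
Conditions: Cp2TiMe2 (3 equiv), toluene, 65 °C, dark; filtration through basic alumina
Reagents that add atoms: bis(cyclopentadienyl)dimethyltitanium (Cp2TiMe2), [CH3-].[CH3-].[Ti+4].c1cc[cH-]c1.c1cc[cH-]c1
Why: Petasis methylenation of the lactone-type carbonyl through the titanocene methylidene of tetravalent titanium ([2+2] addition and cycloreversion); the reagent is non-acidic and leaves MOM ethers and the hindered alkenes unchanged.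

**Step 14**
Reactants: 23 2-[2,4-bis(methoxymethoxy)phenyl]-5,7-bis(methoxymethoxy)-4-methylidene-6-(3-methylbut-2-en-1-yl)-8-[(2R)-lavandulyl]-4H-1,3-benzodioxine
Product: 25 (2S)-2-[2,4-bis(methoxymethoxy)phenyl]-5,7-bis(methoxymethoxy)-6-(3-methylbut-2-en-1-yl)-8-[(2R)-lavandulyl]chroman-4-one, via oxocarbenium–enol ion pair 24 (not isolated)
Conditions: 3,3′-bis(2,4,6-triisopropylphenyl)-1,1′-binaphthyl-2,2′-diyl hydrogen phosphate (5 mol %, the enantiomer that furnishes the drawn C2 configuration), toluene, 5 Å molecular sieves, −30 °C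
Reagents that add atoms: none
Why: Proposed new method: the chiral phosphoric acid should cleave the acetal bond between C2 and the enol-ether oxygen (directly, or after reversible C-protonation of the enol ether) to give a contact ion pair of the O1-aryl oxocarbenium ion at C2, stabilised by ring oxygen O1 and by the ortho and para oxygens of ring B, and the C3=C4 enol, both held by the chiral phosphate; collapse through carbon forms the C2–C3 bond and converts the 1,3-benzodioxine into the chroman-4-one. The closest known reaction types are the Petasis–Ferrier rearrangement of 4-methylidene-1,3-dioxanes with aluminium Lewis acids and the chiral phosphoric acid-catalysed aza-Petasis–Ferrier rearrangement of hemiaminal vinyl ethers. Ring C closes in a 6-(enolendo)-endo-trig mode. The new stereocentre C2 is controlled by the catalyst alone: ionisation erases the racemic acetal centre, both epimers of 23 converge on the same planar ion pair, and the phosphate bridges the enol OH and the cation so that one face is attacked. The step needs C- over O-recombination and no later erosion: O-recombination only regenerates 23 while C-attack is irreversible, the product is a benzylic ether without the second acetal oxygen and should ionise far less readily at −30 °C, molecular sieves prevent hydrolysis of the enol ether, and Prins closure onto the lavandulyl alkenes would need a seven- or eight-membered ring.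

**Step 15**
Reactants: 25 (2S)-2-[2,4-bis(methoxymethoxy)phenyl]-5,7-bis(methoxymethoxy)-6-(3-methylbut-2-en-1-yl)-8-[(2R)-lavandulyl]chroman-4-one
Product: 26 Kushenol B [(2S)-2-(2,4-dihydroxyphenyl)-5,7-dihydroxy-6-(3-methylbut-2-en-1-yl)-8-[(2R)-lavandulyl]chroman-4-one]
Conditions: Me3SiOTf (10 equiv), 2,2′-bipyridyl (15 equiv), MeCN, 0 → 25 °C; then H2O, NaHCO3 work-up
Reagents that add atoms: none
Why: Silyl-transfer cleavage of aryl MOM ethers (aryl trimethylsilyl ethers form and hydrolyse on work-up) under buffered aprotic conditions, which avoids acid-induced chroman formation from the ortho-prenyl phenols and base-induced ring opening to the chalcone that would scramble C2.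

**Compound list**
1 | (S)-4-benzyl-1,3-oxazolidin-2-one | O=C1N[C@@H](Cc2ccccc2)CO1 | starting material
2 | 3-methylbut-2-enoyl chloride | CC(C)=CC(Cl)=O | starting material
3 | lithium (S)-4-benzyl-2-oxo-1,3-oxazolidin-3-ide | [Li+].O=C1[N-][C@@H](Cc2ccccc2)CO1 | intermediate
4 | (S)-4-benzyl-3-(3-methylbut-2-enoyl)-1,3-oxazolidin-2-one | CC(C)=CC(=O)N1[C@@H](Cc2ccccc2)COC1=O | intermediate
5 | 1-bromo-3-methylbut-2-ene (prenyl bromide) | CC(C)=CCBr | starting material
6 | sodium Z(O)-dienolate of 4 | [Na+].C=C(C)/C=C(\[O-])N1[C@@H](Cc2ccccc2)COC1=O | intermediate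
7 | (4S)-4-benzyl-3-[(2S)-5-methyl-2-(prop-1-en-2-yl)hex-4-enoyl]-1,3-oxazolidin-2-one | C=C(C)[C@H](CC=C(C)C)C(=O)N1[C@@H](Cc2ccccc2)COC1=O | intermediate
8 | (S)-lavandulol | C=C(C)[C@H](CC=C(C)C)CO | intermediate
9 | (S)-lavandulyl iodide | C=C(C)[C@H](CC=C(C)C)CI | intermediate
10 | methyl 2,4,6-trihydroxybenzoate | COC(=O)c1c(O)cc(O)cc1O | starting material
11 | methyl 2-hydroxy-4,6-bis(methoxymethoxy)benzoate | COC(=O)c1c(O)cc(OCOC)cc1OCOC | intermediate
12 | methyl 2-hydroxy-3-iodo-4,6-bis(methoxymethoxy)benzoate | COC(=O)c1c(O)c(I)c(OCOC)cc1OCOC | intermediate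
13 | (S)-lavandulylzinc iodide (LiCl complex) | C=C(C)[C@H](CC=C(C)C)C[Zn]I | intermediate
14 | methyl 2-hydroxy-4,6-bis(methoxymethoxy)-3-[(2R)-lavandulyl]benzoate | COC(=O)c1c(O)c(C[C@@H](CC=C(C)C)C(C)=C)c(OCOC)cc1OCOC | intermediate
15 | methyl 4,6-bis(methoxymethoxy)-2-[(3-methylbut-2-en-1-yl)oxy]-3-[(2R)-lavandulyl]benzoate | COC(=O)c1c(OCC=C(C)C)c(C[C@@H](CC=C(C)C)C(C)=C)c(OCOC)cc1OCOC | intermediate
16 | ortho-dienone: methyl 2,4-bis(methoxymethoxy)-5-[(2R)-lavandulyl]-5-(2-methylbut-3-en-2-yl)-6-oxocyclohexa-1,3-diene-1-carboxylate (both epimers at the ring carbon) | COC(=O)C1=C(OCOC)C=C(OCOC)C(C[C@@H](CC=C(C)C)C(C)=C)(C(C)(C)C=C)C1=O | intermediate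
17 | methyl 2-hydroxy-4,6-bis(methoxymethoxy)-5-(3-methylbut-2-en-1-yl)-3-[(2R)-lavandulyl]benzoate | COC(=O)c1c(O)c(C[C@@H](CC=C(C)C)C(C)=C)c(OCOC)c(CC=C(C)C)c1OCOC | intermediate
18 | 2-hydroxy-4,6-bis(methoxymethoxy)-5-(3-methylbut-2-en-1-yl)-3-[(2R)-lavandulyl]benzoic acid | OC(=O)c1c(O)c(C[C@@H](CC=C(C)C)C(C)=C)c(OCOC)c(CC=C(C)C)c1OCOC | intermediate
19 | 2,4-dihydroxybenzaldehyde | O=Cc1ccc(O)cc1O | starting material
20 | 2,4-bis(methoxymethoxy)benzaldehyde | O=Cc1ccc(OCOC)cc1OCOC | intermediate
21 | trimethylsilyl ester and trimethylsilyl ether of 18 | C[Si](C)(C)OC(=O)c1c(O[Si](C)(C)C)c(C[C@@H](CC=C(C)C)C(C)=C)c(OCOC)c(CC=C(C)C)c1OCOC | intermediate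
22 | 2-[2,4-bis(methoxymethoxy)phenyl]-5,7-bis(methoxymethoxy)-6-(3-methylbut-2-en-1-yl)-8-[(2R)-lavandulyl]-4H-1,3-benzodioxin-4-one (both C2 epimers) | O=C1OC(c3ccc(OCOC)cc3OCOC)Oc2c(C[C@@H](CC=C(C)C)C(C)=C)c(OCOC)c(CC=C(C)C)c(OCOC)c12 | intermediate
23 | 2-[2,4-bis(methoxymethoxy)phenyl]-5,7-bis(methoxymethoxy)-4-methylidene-6-(3-methylbut-2-en-1-yl)-8-[(2R)-lavandulyl]-4H-1,3-benzodioxine (both C2 epimers) | C=C1OC(c3ccc(OCOC)cc3OCOC)Oc2c(C[C@@H](CC=C(C)C)C(C)=C)c(OCOC)c(CC=C(C)C)c(OCOC)c12 | intermediate
24 | ring-opened O1-aryl oxocarbenium/enol pair held by the phosphate (drawn as the zwitterion) | C=C([O-])c1c(OCOC)c(CC=C(C)C)c(OCOC)c(C[C@@H](CC=C(C)C)C(C)=C)c1[O+]=Cc1ccc(OCOC)cc1OCOC | intermediate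
25 | (2S)-2-[2,4-bis(methoxymethoxy)phenyl]-5,7-bis(methoxymethoxy)-6-(3-methylbut-2-en-1-yl)-8-[(2R)-lavandulyl]chroman-4-one | C=C(C)[C@H](CC=C(C)C)Cc1c(OCOC)c(CC=C(C)C)c(OCOC)c2c1O[C@H](c1ccc(OCOC)cc1OCOC)CC2=O | intermediate
26 | Kushenol B | C=C(C)[C@H](CC=C(C)C)Cc1c(O)c(CC=C(C)C)c(O)c2c1O[C@H](c1ccc(O)cc1O)CC2=O | target

**Step count:** 15 steps in total. The longest linear sequence is 12 steps (steps 1–4, 7–10, 12–15).

**Steps most likely to fail**

Step 14. What may go wrong: poor facial discrimination in the ion pair, diversion of the enol ether by C-protonation and hydrolysis, or slow acid-mediated epimerisation at C2 after ring closure. The fallback sets out from 18 and returns at 25 by the classical chalcone route. Acid 18 with MeLi (3.5 equiv, THF, 0 °C, Me3SiCl quench) should give the 2-hydroxyacetophenone F1. Claisen–Schmidt condensation of this ketone with aldehyde 20 (KOH, EtOH/H2O, 25 °C) should give the 2′-hydroxychalcone F2. NaOAc in refluxing EtOH should close the pyranone by oxa-Michael addition to a mixture of 25 and its (2R)-epimer F3. The two are diastereomers because of the lavandulyl centre and would be separated by preparative HPLC, with the wrong epimer re-equilibrated under the same NaOAc conditions and recycled.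

Step 7. What may go wrong: loss of the alkyl partner by β-hydride elimination from the alkylpalladium intermediate (the β-hydrogen is allylic), skeletal scrambling of the homoallylic radical during zinc insertion, or protonolysis of the organozinc by the phenol. The fallback sets out from 9 and 12 and returns at 14. Lithium–iodine exchange on 9 (t-BuLi, Et2O, −78 °C) should give (S)-lavandulyllithium F4. Trapping with 9-methoxy-9-borabicyclo[3.3.1]nonane should give the lithium B-lavandulyl borinate F5. This is coupled with 12 in a B-alkyl Suzuki–Miyaura reaction (Pd(dppf)Cl2, K3PO4, DMF/H2O, 25 °C) to give 14.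

Step 9. What may go wrong: ionisation of the prenyl ether with loss of the prenyl group instead of the double sigmatropic shift, or stalling at a dienone. The fallback sets out from 12 and returns at 17 by cross-coupling instead of rearrangement. Bromination of 12 (N-bromosuccinimide, CH2Cl2, 0 °C) at the only free ring position should give methyl 5-bromo-2-hydroxy-3-iodo-4,6-bis(methoxymethoxy)benzoate F6. Chemoselective Negishi coupling at the C–I bond with 13 (Pd(OAc)2, CPhos, THF, 25 °C) should give methyl 5-bromo-2-hydroxy-4,6-bis(methoxymethoxy)-3-[(2R)-lavandulyl]benzoate F7. Stille coupling with tributyl(3-methylbut-2-en-1-yl)stannane (Pd(PPh3)4, DMF, 90 °C) should then deliver 17.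

**Further compounds**
F1 | step 14 | 1-[2-hydroxy-4,6-bis(methoxymethoxy)-5-(3-methylbut-2-en-1-yl)-3-[(2R)-lavandulyl]phenyl]ethan-1-one | CC(=O)c1c(O)c(C[C@@H](CC=C(C)C)C(C)=C)c(OCOC)c(CC=C(C)C)c1OCOC
F2 | step 14 | (E)-3-[2,4-bis(methoxymethoxy)phenyl]-1-[2-hydroxy-4,6-bis(methoxymethoxy)-5-(3-methylbut-2-en-1-yl)-3-[(2R)-lavandulyl]phenyl]prop-2-en-1-one | O=C(/C=C/c1ccc(OCOC)cc1OCOC)c1c(O)c(C[C@@H](CC=C(C)C)C(C)=C)c(OCOC)c(CC=C(C)C)c1OCOC
F3 | step 14 | (2R)-2-[2,4-bis(methoxymethoxy)phenyl]-5,7-bis(methoxymethoxy)-6-(3-methylbut-2-en-1-yl)-8-[(2R)-lavandulyl]chroman-4-one | C=C(C)[C@H](CC=C(C)C)Cc1c(OCOC)c(CC=C(C)C)c(OCOC)c2c1O[C@@H](c1ccc(OCOC)cc1OCOC)CC2=O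
F4 | step 7 | (S)-lavandulyllithium | C=C(C)[C@H](CC=C(C)C)C[Li]
F5 | step 7 | lithium B-methoxy-B-[(S)-lavandulyl]-9-borabicyclo[3.3.1]nonane borinate | [Li+].CO[B-]1(C[C@@H](CC=C(C)C)C(C)=C)C2CCCC1CCC2
F6 | step 9 | methyl 5-bromo-2-hydroxy-3-iodo-4,6-bis(methoxymethoxy)benzoate | COC(=O)c1c(O)c(I)c(OCOC)c(Br)c1OCOC
F7 | step 9 | methyl 5-bromo-2-hydroxy-4,6-bis(methoxymethoxy)-3-[(2R)-lavandulyl]benzoate | COC(=O)c1c(O)c(C[C@@H](CC=C(C)C)C(C)=C)c(OCOC)c(Br)c1OCOC
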